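**Plan**

- Retrosynthesis: removing the two benzoates, the two benzyl ethers and one diphenylmethylene ketal leads back to the symmetric 2,5-diaryl-3,6-dihydroxy-1,4-benzoquinone. Its diethyl ether is then cut at C1–C6 and C4–C5 of the central ring.
- Enabling feature: at the quinone level the central ring is a four-carbon maleoyl unit O=C1–C2(OEt)=C3(Ar)–C4=O, the ring carbons of a squarate-derived cyclobutenedione, joined to the two carbons C5(OEt)≡C6(Ar) of an aryl ynol ether.
- Further cuts: the C3–aryl bond (aryllithium plus diethyl squarate) and the C6–aryl bond (Negishi coupling of ethoxyethynylzinc chloride).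
- Forward order: four-membered cyclobutenedione, then cobalt-mediated expansion to the six-membered quinone ring, then hydrolysis and reduction to the arene, then a ketal on one catechol and benzoates on the other, then global hydrogenolysis.
- Stereochemistry: the target has no stereocentre. The selectivity questions are 2,5- versus 2,6-regiochemistry in the ring closure and the differentiation of two equivalent catechols.

Key step: step 3

Remark on the chemistry: the target is achiral, so only regiochemistry has to be controlled; in the SMILES of the cobalt complexes 11 and 12 the dative bonds are drawn as charge-separated bonds.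

**Route**

Step 1
Reactants: 1 1-(benzyloxy)-4-bromobenzene; 2 diethyl squarate
Product: 5 3-[4-(benzyloxy)phenyl]-4-ethoxycyclobut-3-ene-1,2-dione, via aryllithium 3 (not isolated), via hydroxycyclobutenone adduct 4 (not isolated)
Conditions: n-BuLi, THF, −78 °C; add to 2, THF, −78 °C; 1 M HCl quench; crude adduct, conc. HCl (cat.), CH2Cl2, rt
Reagents that add atoms: water, O (supplies the oxygen of the new carbonyl after ionisation of the carbinol)
Why: Bromine–lithium exchange gives the aryllithium, which adds 1,2 to one squarate carbonyl; acid ionises the tertiary carbinol, water captures the ethoxy-stabilised cyclobutenyl cation and ethanol is lost, the standard organolithium addition–acid rearrangement route from squarate esters to 3-aryl-4-alkoxycyclobutenediones.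

Step 2
Reactants: 6 ethoxyacetylene; 7 1-(benzyloxy)-4-iodobenzene
Product: 10 1-(benzyloxy)-4-(ethoxyethynyl)benzene, via lithium ethoxyacetylide 8 (not isolated), via ethoxyethynylzinc chloride 9 (not isolated)
Conditions: n-BuLi, THF, −78 °C; ZnCl2, THF, −78 to 0 °C; 7, Pd(PPh3)4 (5 mol%), THF, rt; NaHCO3 work-up, basic Al2O3 chromatography
Reagents that add atoms: none
Why: Negishi coupling, in which the alkynylzinc chloride transmetalates to the arylpalladium iodide formed by oxidative addition to zerovalent palladium; the absence of amine, copper salt and acid spares the sensitive ynol ether.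

Step 3
Reactants: 5 3-[4-(benzyloxy)phenyl]-4-ethoxycyclobut-3-ene-1,2-dione; 10 1-(benzyloxy)-4-(ethoxyethynyl)benzene
Product: 13 2,5-bis[4-(benzyloxy)phenyl]-3,6-diethoxy-1,4-benzoquinone, via bis(triphenylphosphine) maleoylcobalt chloride 11 (not isolated), via dimethylglyoxime pyridine maleoylcobalt chloride 12 (not isolated)
Conditions: ClCo(PPh3)3 (1.1 equiv), PhH, rt; dimethylglyoxime, pyridine, rt; volatiles off, crude complex triturated with Et2O (removes PPh3 and pyridine); 10 (1.5 equiv), SnCl4 (1.2 equiv), CH2Cl2, 0 °C to rt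
Reagents that add atoms: none
Why: Monovalent cobalt adds oxidatively into the strained C1–C4 bond between the two carbonyl carbons of 5 to give the five-membered bis-acyl cobaltacycle 11 of trivalent cobalt; exchange of both phosphines for dimethylglyoxime and pyridine gives the octahedral complex 12, from which SnCl4 loosens the chloride and opens a site for the alkyne. The ynol ether 10 coordinates and inserts into the Co–C1 acyl bond with its aryl-bearing carbon C6 bonding to C1, and the resulting seven-membered cobaltacycle closes the six-membered ring by C4–C5 reductive elimination, a formal [4+2] union of the four-carbon maleoyl unit with the two alkyne carbons. The closest known reaction type is the quinone synthesis from maleoyl- and phthaloylcobalt complexes and alkynes under Lewis-acid activation. No stereocentre is formed. The selectivity needed is 2,5- rather than 2,6-placement of the two ethoxy groups: the ynol ether is polarised with C6 nucleophilic and C5 oxocarbenium-like, while C1 (cross-conjugated, next to the ethoxy-bearing carbon) is the more electrophilic acyl carbon and C4 is deactivated as a vinylogous ester carbonyl, so the matched pairing of C6 with C1 and C5 with C4 should give the para-terphenyl quinone.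

Step 4
Reactants: 13 2,5-bis[4-(benzyloxy)phenyl]-3,6-diethoxy-1,4-benzoquinone
Product: 14 2,5-bis[4-(benzyloxy)phenyl]-3,6-dihydroxy-1,4-benzoquinone
Conditions: 2 M NaOH aq, 1,4-dioxane, 70 °C; then 1 M HCl
Reagents that add atoms: sodium hydroxide, [Na+].[OH-] (its oxygen becomes each new enol hydroxyl)
Why: Each ethoxy group sits on the β-carbon of a quinone enone, so hydroxide adds and ethoxide leaves (addition–elimination, a vinylogous ester saponification), while the benzyl aryl ethers are inert to base.

Step 5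
Reactants: 14 2,5-bis[4-(benzyloxy)phenyl]-3,6-dihydroxy-1,4-benzoquinone
Product: 15 4,4''-bis(benzyloxy)-[1,1':4',1''-terphenyl]-2',3',5',6'-tetrol
Conditions: Na2S2O4, THF–H2O, rt, Ar; extracted under Ar and used at once
Reagents that add atoms: none
Why: Dithionite reduction of a quinone to its hydroquinone, here giving the 1,2,4,5-tetrahydroxybenzene core with two equivalent catechols and leaving the benzyl ethers untouched.

Step 6
Reactants: 15 4,4''-bis(benzyloxy)-[1,1':4',1''-terphenyl]-2',3',5',6'-tetrol
Product: 16 4,7-bis[4-(benzyloxy)phenyl]-2,2-diphenyl-1,3-benzodioxole-5,6-diol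
Conditions: Ph2CCl2 (0.7 equiv), K2CO3, MeCN, rt to 40 °C, Ar
Reagents that add atoms: dichlorodiphenylmethane, ClC(Cl)(c1ccccc1)c1ccccc1
Why: Catechol ketalisation with a gem-dichloride through the chlorodiphenylmethyl aryl ether and five-ring closure; the two catechols are equivalent, so preference for the mono ketal rests on a deficiency of reagent, and unreacted 15 should be recoverable (as acidic 14 after aerial oxidation) for recycling.

Step 7
Reactants: 16 4,7-bis[4-(benzyloxy)phenyl]-2,2-diphenyl-1,3-benzodioxole-5,6-diol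
Product: 17 4,7-bis[4-(benzyloxy)phenyl]-2,2-diphenyl-1,3-benzodioxole-5,6-diyl dibenzoate
Conditions: BzCl (2.5 equiv), pyridine, DMAP (cat.), CH2Cl2, 0 °C to rt
Reagents that add atoms: benzoyl chloride, O=C(Cl)c1ccccc1
Why: DMAP-catalysed O-acylation of the only two free hydroxyls; ketal and benzyl ethers are stable to acyl chloride and pyridine.

Step 8
Reactants: 17 4,7-bis[4-(benzyloxy)phenyl]-2,2-diphenyl-1,3-benzodioxole-5,6-diyl dibenzoate
Product: 18 4,4'',5',6'-tetrahydroxy-[1,1':4',1''-terphenyl]-2',3'-diyl dibenzoate (target, CNP0216579.0)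
Conditions: H2 (1 atm), Pd(OH)2/C, THF–EtOAc, rt; work-up under Ar
Reagents that add atoms: none
Why: Catalytic hydrogenolysis cleaves the benzylic C–O bonds of both benzyl ethers and of the diphenylmethylene ketal in one operation while aryl benzoates are inert, and the benzoates cannot migrate to the freed catechol because the two oxygen pairs are separated by the aryl-bearing carbons.

**Compound list**

1 | 1-(benzyloxy)-4-bromobenzene | Brc1ccc(OCc2ccccc2)cc1 | starting material
2 | diethyl squarate (3,4-diethoxycyclobut-3-ene-1,2-dione) | CCOC1=C(OCC)C(=O)C1=O | starting material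
3 | [4-(benzyloxy)phenyl]lithium | [Li]c1ccc(OCc2ccccc2)cc1 | intermediate
4 | 4-[4-(benzyloxy)phenyl]-2,3-diethoxy-4-hydroxycyclobut-2-en-1-one (racemic) | CCOC1=C(OCC)C(O)(c2ccc(OCc3ccccc3)cc2)C1=O | intermediate
5 | 3-[4-(benzyloxy)phenyl]-4-ethoxycyclobut-3-ene-1,2-dione | CCOC1=C(c2ccc(OCc3ccccc3)cc2)C(=O)C1=O | intermediate
6 | ethoxyacetylene | CCOC#C | starting material
7 | 1-(benzyloxy)-4-iodobenzene | Ic1ccc(OCc2ccccc2)cc1 | starting material
8 | lithium ethoxyacetylide | [Li]C#COCC | intermediate
9 | (ethoxyethynyl)zinc chloride | CCOC#C[Zn]Cl | intermediate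
10 | 1-(benzyloxy)-4-(ethoxyethynyl)benzene | CCOC#Cc1ccc(OCc2ccccc2)cc1 | intermediate
11 | chlorobis(triphenylphosphine){2-[4-(benzyloxy)phenyl]-3-ethoxy-1,4-dioxobut-2-ene-1,4-diyl}cobalt (trivalent cobalt) | CCOC1=C(c2ccc(OCc3ccccc3)cc2)C(=O)[Co-2](Cl)([P+](c2ccccc2)(c2ccccc2)c2ccccc2)([P+](c2ccccc2)(c2ccccc2)c2ccccc2)C1=O | intermediate
12 | chloro(dimethylglyoxime)(pyridine){2-[4-(benzyloxy)phenyl]-3-ethoxy-1,4-dioxobut-2-ene-1,4-diyl}cobalt (trivalent cobalt) | CCOC1=C(c2ccc(OCc3ccccc3)cc2)C(=O)[Co-3]2(Cl)([n+]3ccccc3)(C1=O)[N+](O)=C(C)C(C)=[N+]2O | intermediate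
13 | 2,5-bis[4-(benzyloxy)phenyl]-3,6-diethoxy-1,4-benzoquinone | CCOC1=C(c2ccc(OCc3ccccc3)cc2)C(=O)C(OCC)=C(c2ccc(OCc3ccccc3)cc2)C1=O | intermediate
14 | 2,5-bis[4-(benzyloxy)phenyl]-3,6-dihydroxy-1,4-benzoquinone | OC1=C(c2ccc(OCc3ccccc3)cc2)C(=O)C(O)=C(c2ccc(OCc3ccccc3)cc2)C1=O | intermediate
15 | 4,4''-bis(benzyloxy)-[1,1':4',1''-terphenyl]-2',3',5',6'-tetrol | Oc1c(O)c(-c2ccc(OCc3ccccc3)cc2)c(O)c(O)c1-c1ccc(OCc2ccccc2)cc1 | intermediate
16 | 4,7-bis[4-(benzyloxy)phenyl]-2,2-diphenyl-1,3-benzodioxole-5,6-diol | Oc1c(O)c(-c2ccc(OCc3ccccc3)cc2)c2OC(c3ccccc3)(c3ccccc3)Oc2c1-c1ccc(OCc2ccccc2)cc1 | intermediate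
17 | 4,7-bis[4-(benzyloxy)phenyl]-2,2-diphenyl-1,3-benzodioxole-5,6-diyl dibenzoate | O=C(Oc1c(OC(=O)c2ccccc2)c(-c2ccc(OCc3ccccc3)cc2)c2OC(c3ccccc3)(c3ccccc3)Oc2c1-c1ccc(OCc2ccccc2)cc1)c1ccccc1 | intermediate
18 | 4,4'',5',6'-tetrahydroxy-[1,1':4',1''-terphenyl]-2',3'-diyl dibenzoate | O=C(Oc1c(OC(=O)c2ccccc2)c(-c2ccc(O)cc2)c(O)c(O)c1-c1ccc(O)cc1)c1ccccc1 | target

**Step count**

Total: 8 steps. Longest linear sequence: 7 steps (steps 1, 3, 4, 5, 6, 7, 8, from 1 and 2); step 2 is a one-step branch.

**Steps most likely to fail**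

Step 3. The ynol ether may be consumed by SnCl4 (oligomerisation, or hydration by trace water) faster than it inserts. Insertion may also leak towards the 2,6-diethoxy regioisomer, because the para-alkoxyphenyl group at C3 also donates into the C1 acyl group and narrows the difference between the two acyl carbons. The fallback sets out from 1 and returns at 14; it takes the central ring from a preformed quinone and makes both aryl–quinone bonds by cross-coupling. Bromide 1 is lithiated as in step 1 (aryllithium 3), borylated with B(OiPr)3 and hydrolysed to 4-(benzyloxy)phenylboronic acid F1. Tetrabromo-1,4-benzoquinone and NaOMe in MeOH should give 2,5-dibromo-3,6-dimethoxy-1,4-benzoquinone F2. Double Suzuki–Miyaura coupling of F2 with F1 (Pd(PPh3)4, K2CO3, 1,4-dioxane, 85 °C) should give 2,5-bis[4-(benzyloxy)phenyl]-3,6-dimethoxy-1,4-benzoquinone F3, and NaOH hydrolysis under the conditions of step 4 converts it into 14.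

Step 6. Ketalisation may run past the mono stage to the bis-ketal, giving a statistical mixture, and the tetrol may re-oxidise in the basic medium. The fallback sets out from 14 and returns at 16; it differentiates the two halves at the quinone stage, where the first hydrolysis of a bis(vinylogous ester) deactivates the second. Compound 14 is O-allylated (allyl bromide, K2CO3, DMF) to 2,5-bis(allyloxy)-3,6-bis[4-(benzyloxy)phenyl]-1,4-benzoquinone F4. One equivalent of NaOH (THF–H2O, rt) should remove a single allyl group, because the resulting vinylogous carboxylate anion resists further attack, giving 2-(allyloxy)-5-hydroxy-3,6-bis[4-(benzyloxy)phenyl]-1,4-benzoquinone F5. Na2S2O4 reduction gives 3'-(allyloxy)-4,4''-bis(benzyloxy)-[1,1':4',1''-terphenyl]-2',5',6'-triol F6, which holds only one catechol. Ph2CCl2 and K2CO3 in MeCN convert it into 6-(allyloxy)-4,7-bis[4-(benzyloxy)phenyl]-2,2-diphenyl-1,3-benzodioxol-5-ol F7. Tsuji–Trost deallylation (Pd(PPh3)4, morpholine, THF, rt) then frees the second catechol and delivers 16.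

Step 2. The ynol ether may be lost by hydration or acid-induced decomposition during coupling and purification, and the alkynylzinc reagent may homocouple. The fallback sets out from 7 and returns at 10; it forms the triple bond by elimination instead of coupling. Iodide 7 is converted into the aryl Grignard reagent (iPrMgCl·LiCl, THF, −20 °C) and acylated with 2-ethoxy-N-methoxy-N-methylacetamide to give 1-[4-(benzyloxy)phenyl]-2-ethoxyethan-1-one F8. LiN(SiMe3)2 and PhNTf2 (THF, −78 °C) should give, through the chelated enolate, (Z)-1-[4-(benzyloxy)phenyl]-2-ethoxyethenyl trifluoromethanesulfonate F9. Anti-elimination of triflate with KOtBu (THF, −78 °C) gives 10.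

**Further compounds**

F1 | step 3 | 4-(benzyloxy)phenylboronic acid | OB(O)c1ccc(OCc2ccccc2)cc1
F2 | step 3 | 2,5-dibromo-3,6-dimethoxy-1,4-benzoquinone | COC1=C(Br)C(=O)C(OC)=C(Br)C1=O
F3 | step 3 | 2,5-bis[4-(benzyloxy)phenyl]-3,6-dimethoxy-1,4-benzoquinone | COC1=C(c2ccc(OCc3ccccc3)cc2)C(=O)C(OC)=C(c2ccc(OCc3ccccc3)cc2)C1=O
F4 | step 6 | 2,5-bis(allyloxy)-3,6-bis[4-(benzyloxy)phenyl]-1,4-benzoquinone | C=CCOC1=C(c2ccc(OCc3ccccc3)cc2)C(=O)C(OCC=C)=C(c2ccc(OCc3ccccc3)cc2)C1=O
F5 | step 6 | 2-(allyloxy)-5-hydroxy-3,6-bis[4-(benzyloxy)phenyl]-1,4-benzoquinone | C=CCOC1=C(c2ccc(OCc3ccccc3)cc2)C(=O)C(O)=C(c2ccc(OCc3ccccc3)cc2)C1=O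
F6 | step 6 | 3'-(allyloxy)-4,4''-bis(benzyloxy)-[1,1':4',1''-terphenyl]-2',5',6'-triol | C=CCOc1c(O)c(-c2ccc(OCc3ccccc3)cc2)c(O)c(O)c1-c1ccc(OCc2ccccc2)cc1
F7 | step 6 | 6-(allyloxy)-4,7-bis[4-(benzyloxy)phenyl]-2,2-diphenyl-1,3-benzodioxol-5-ol | C=CCOc1c(O)c(-c2ccc(OCc3ccccc3)cc2)c2OC(c3ccccc3)(c3ccccc3)Oc2c1-c1ccc(OCc2ccccc2)cc1
F8 | step 2 | 1-[4-(benzyloxy)phenyl]-2-ethoxyethan-1-one | CCOCC(=O)c1ccc(OCc2ccccc2)cc1
F9 | step 2 | (Z)-1-[4-(benzyloxy)phenyl]-2-ethoxyethenyl trifluoromethanesulfonate | CCO/C=C(\OS(=O)(=O)C(F)(F)F)c1ccc(OCc2ccccc2)cc1
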